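The route rests on cutting the bond between the CH2OH carbon and the methine carbon that carries the vanillate ether oxygen. That methine is the alpha-carbon of the syringyl aryl ketone, flanked by the C=O and the aryloxy oxygen, so it is both the natural enolate carbon and a configurationally fragile centre. The key step therefore comes late. A chiral Sc(OTf)3-bipyridinediol complex adds aqueous formaldehyde to an achiral, geometrically pure (Z)-trimethylsilyl enol ether, forming the last C-C bond and the only stereocentre in one non-basic operation. The precursor is the enol ether of a bis-benzyl-protected aryloxy ketone assembled from acetosyringone and vanillic acid. One neutral hydrogenolysis finishes the synthesis.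

Key step: step 6

Assumption: the sense of induction of the scandium-bipyridinediol catalyst on an alpha-aryloxy enolate is not known, so the route is written with the (R,R)-ligand, the (S,S)-ligand takes its place if 10 proves to be the S enantiomer, and the configuration is to be checked on 10 before step 7.

Step 1
Reactants: 1 acetosyringone (1-(4-hydroxy-3,5-dimethoxyphenyl)ethan-1-one)
Product: 2 1-[4-(benzyloxy)-3,5-dimethoxyphenyl]ethan-1-one (4-O-benzylacetosyringone)
Conditions: BnBr (1.1 equiv), K2CO3 (1.5 equiv), DMF, 60 °C
Reagents that add atoms: benzyl bromide, BrCc1ccccc1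
Why: Williamson ether synthesis, in which the para-acyl phenol is acidic enough for carbonate, gentle heating overcomes the flanking of the oxygen by two methoxy groups, and the methyl ketone is inert to this weak base.

Step 2
Reactants: 2 1-[4-(benzyloxy)-3,5-dimethoxyphenyl]ethan-1-one
Product: 3 1-[4-(benzyloxy)-3,5-dimethoxyphenyl]-2-bromoethan-1-one
Conditions: PhNMe3Br3 (1.0 equiv), THF, 0 °C to rt
Reagents that add atoms: phenyltrimethylammonium tribromide, C[N+](C)(C)c1ccccc1.[Br-].BrBr
Why: Acid-catalysed alpha-bromination of an aryl methyl ketone through its enol, where the tribromide salt in THF keeps free bromine low (the established way to spare an electron-rich ring) and the bromoketone enolises more slowly than 2, so that one equivalent should stop at the monobromide.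

Step 3
Reactants: 4 vanillic acid (4-hydroxy-3-methoxybenzoic acid)
Product: 5 benzyl 4-hydroxy-3-methoxybenzoate (benzyl vanillate)
Conditions: BnBr (1.0 equiv), KHCO3 (1.2 equiv), DMF, 40 °C
Reagents that add atoms: benzyl bromide, BrCc1ccccc1
Why: Chemoselective SN2 esterification by carboxylate alkylation, in which hydrogencarbonate ionises the carboxylic acid but hardly the much less acidic phenol, so that one equivalent of benzyl bromide should end up on the carboxylate only.

Step 4
Reactants: 3 1-[4-(benzyloxy)-3,5-dimethoxyphenyl]-2-bromoethan-1-one; 5 benzyl vanillate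
Product: 6 benzyl 4-{2-[4-(benzyloxy)-3,5-dimethoxyphenyl]-2-oxoethoxy}-3-methoxybenzoate (achiral aryloxy ketone)
Conditions: K2CO3 (1.5 equiv), acetone, rt
Reagents that add atoms: none
Why: Williamson ether synthesis, in which the phenoxide of 5 displaces bromide from the very reactive phenacyl-type bromide 3 by SN2 at room temperature (the standard assembly of aryloxyacetophenones), while carbonate in acetone harms neither the benzyl ester nor the product methylene.

Step 5
Reactants: 6 benzyl 4-{2-[4-(benzyloxy)-3,5-dimethoxyphenyl]-2-oxoethoxy}-3-methoxybenzoate
Product: 8 benzyl 4-({(Z)-2-[4-(benzyloxy)-3,5-dimethoxyphenyl]-2-[(trimethylsilyl)oxy]ethenyl}oxy)-3-methoxybenzoate, via lithium Z-enolate 7 (not isolated)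
Conditions: LiN(SiMe3)2 (1.1 equiv), THF, -78 °C; then Me3SiCl (1.3 equiv), -78 to 0 °C; evaporation, dry toluene, filtration under argon, no aqueous work-up
Reagents that add atoms: chlorotrimethylsilane, C[Si](C)(C)Cl
Why: Kinetic deprotonation and O-silylation (silyl enol ether synthesis), in which the hindered amide removes only the acidic OCH2C=O proton, the reluctance of an aryl ketone to place the alpha-substituent next to its ring and the five-membered lithium chelate between enolate oxygen and aryloxy oxygen both point to the Z enolate, the silyl chloride traps it on oxygen with retention of geometry, and the non-enolisable benzoate ester is not attacked at -78 °C.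

Step 6
Reactants: 8 (Z)-trimethylsilyl enol ether; 9 formaldehyde (commercial 37% aqueous solution)
Product: 10 benzyl 4-({(2R)-1-[4-(benzyloxy)-3,5-dimethoxyphenyl]-3-hydroxy-1-oxopropan-2-yl}oxy)-3-methoxybenzoate
Conditions: Sc(OTf)3 (10 mol %), (R,R)-6,6'-bis(1-hydroxy-2,2-dimethylpropyl)-2,2'-bipyridine (12 mol %), aq. HCHO (5 equiv), DME/H2O 9:1, -20 °C; cold brine work-up without base
Reagents that add atoms: none
Why: Proposed new method: the tetradentate bipyridinediol wraps Sc(OTf)3 into a water-stable chiral Lewis acid that binds and activates formaldehyde, the electron-rich enol carbon of 8 attacks it through an open transition state, and water then strips the silyl group and protonates the scandium alkoxide, which releases the free beta-hydroxy ketone and the catalyst. The closest known reaction type is the scandium-chiral bipyridine catalysed Mukaiyama aldol hydroxymethylation of (Z)-silicon enolates of propiophenone-type aryl ketones with aqueous formaldehyde, whereas an enolate whose alpha-substituent is an aryloxy group instead of an alkyl group has not been shown. One C-C bond (aryloxy-bearing carbon to CH2OH carbon) is formed and no ring is closed. The new stereocentre is controlled by the ligand alone, which must expose the Re face of the aryloxy-bearing carbon (OAr > C= > H) to give R, and the single Z geometry of 8 ensures that the catalyst meets only one enolate shape. The step also needs C-C bond formation to outrun protodesilylation and to stop after one addition: the extra oxygen donor makes the enol ether more nucleophilic than the alkyl models, and the product cannot re-enolise in the cold, weakly acidic medium, which also protects its configuration. Competing binding of scandium by the ortho-methoxyaryloxy unit is the main uncertainty, but these weak donors would have to displace water and DME, which are present in very large excess.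

Step 7
Reactants: 10 (R)-bis-benzyl-protected hydroxymethyl ketone
Product: 11 4-{[(2R)-3-hydroxy-1-(4-hydroxy-3,5-dimethoxyphenyl)-1-oxopropan-2-yl]oxy}-3-methoxybenzoic acid (CNP0507417.1)
Conditions: H2 (1 atm), 10% Pd/C, EtOAc/THF, rt, stopped after uptake of 2 equiv H2; filtration, evaporation below 30 °C
Reagents that add atoms: none
Why: Heterogeneous catalytic hydrogenolysis of a benzyl ester and a benzyl aryl ether, both of which are cleaved on Pd/C at room temperature and one atmosphere well before an electron-rich aryl ketone is reduced in an aprotic solvent, so that stopping at two equivalents of hydrogen should free the acid and the phenol in a medium without base or strong acid and leave the enolisable R centre untouched.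

Compound list
1 | acetosyringone | CC(=O)c1cc(OC)c(O)c(OC)c1 | starting material
2 | 1-[4-(benzyloxy)-3,5-dimethoxyphenyl]ethan-1-one | CC(=O)c1cc(OC)c(OCc2ccccc2)c(OC)c1 | intermediate
3 | 1-[4-(benzyloxy)-3,5-dimethoxyphenyl]-2-bromoethan-1-one | O=C(CBr)c1cc(OC)c(OCc2ccccc2)c(OC)c1 | intermediate
4 | vanillic acid | COc1cc(C(=O)O)ccc1O | starting material
5 | benzyl vanillate | COc1cc(C(=O)OCc2ccccc2)ccc1O | intermediate
6 | benzyl 4-{2-[4-(benzyloxy)-3,5-dimethoxyphenyl]-2-oxoethoxy}-3-methoxybenzoate | COc1cc(C(=O)OCc2ccccc2)ccc1OCC(=O)c1cc(OC)c(OCc2ccccc2)c(OC)c1 | intermediate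
7 | lithium (Z)-enolate of 6 | COc1cc(C(=O)OCc2ccccc2)ccc1O/C=C(\[O-])c1cc(OC)c(OCc2ccccc2)c(OC)c1.[Li+] | intermediate
8 | (Z)-trimethylsilyl enol ether of 6 | COc1cc(C(=O)OCc2ccccc2)ccc1O/C=C(\O[Si](C)(C)C)c1cc(OC)c(OCc2ccccc2)c(OC)c1 | intermediate
9 | formaldehyde (37% aqueous solution) | C=O | starting material
10 | benzyl 4-({(2R)-1-[4-(benzyloxy)-3,5-dimethoxyphenyl]-3-hydroxy-1-oxopropan-2-yl}oxy)-3-methoxybenzoate | COc1cc(C(=O)OCc2ccccc2)ccc1O[C@H](CO)C(=O)c1cc(OC)c(OCc2ccccc2)c(OC)c1 | intermediate
11 | 4-{[(2R)-3-hydroxy-1-(4-hydroxy-3,5-dimethoxyphenyl)-1-oxopropan-2-yl]oxy}-3-methoxybenzoic acid | COc1cc(C(=O)O)ccc1O[C@H](CO)C(=O)c1cc(OC)c(O)c(OC)c1 | target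

Total step count: 7
Longest linear sequence: 6 steps (steps 1, 2, 4, 5, 6, 7)

Steps most likely to fail

Step 6 (the labelled step). Enantiofacial discrimination may be poor if the oxygen donors of the substrate bind scandium, or protodesilylation back to 6 may outrun C-C bond formation. The fallback gives up asymmetric catalysis for known chemistry and sets out from 6 and 9. Base-mediated aldol hydroxymethylation (catalytic K2CO3, aq. HCHO, 1,4-dioxane, rt), the standard reaction of aryloxyacetophenones, should give the racemic hydroxymethyl ketone F1. Preparative chromatography on a polysaccharide-type chiral stationary phase with a neutral eluent separates it into 10, where the fallback comes back to the route, and the S enantiomer F2. The lability of the centre then becomes an advantage, because a catalytic amount of Et3N in CH2Cl2 turns F2 back into F1 for another pass.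

Step 7. The aryl ketone may be over-reduced, the C-OAr bond next to the carbonyl may be cleaved reductively, or the configuration may erode on the metal surface. The fallback sets out from 10 and takes the carbonyl out of play before hydrogen is used. Reduction under Luche conditions (NaBH4, CeCl3·7H2O, MeOH/THF, -78 °C) should give the (2R)-1,3-diol F3 as a mixture of carbinol epimers, whose ether-bearing centre can no longer enolise. Hydrogenolysis (H2, 10% Pd/C, EtOAc/EtOH, rt), routine for such arylglycerol aryl ethers, then gives the phenolic triol acid F4. DDQ (1.1 equiv, 1,4-dioxane, rt) oxidises only the para-hydroxybenzylic alcohol and leaves the primary alcohol alone. Both epimers converge on the ketone, and the fallback comes back to the route at 11.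

Step 5. Geometric control may be incomplete, or the trimethylsilyl group may be lost by hydrolysis during isolation of an enol ether that cannot be distilled. The fallback sets out from 6 and changes both the enolate surrogate and the origin of its geometry. Soft enolisation with t-BuMe2SiOTf and Et3N (CH2Cl2, 0 °C) runs under equilibrating conditions, where allylic strain between the syringyl ring and the aryloxy group favours the Z isomer. It should give the (Z)-tert-butyldimethylsilyl enol ether F5, which is robust enough for chromatography on deactivated silica or crystallisation to one isomer. F5 then takes the place of 8 in the scandium-catalysed reaction with 9 (longer time or slightly higher temperature) and comes back to the route at 10.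

Further compounds
F1 | step 6 | racemic benzyl 4-({1-[4-(benzyloxy)-3,5-dimethoxyphenyl]-3-hydroxy-1-oxopropan-2-yl}oxy)-3-methoxybenzoate | COc1cc(C(=O)OCc2ccccc2)ccc1OC(CO)C(=O)c1cc(OC)c(OCc2ccccc2)c(OC)c1
F2 | step 6 | benzyl 4-({(2S)-1-[4-(benzyloxy)-3,5-dimethoxyphenyl]-3-hydroxy-1-oxopropan-2-yl}oxy)-3-methoxybenzoate | COc1cc(C(=O)OCc2ccccc2)ccc1O[C@@H](CO)C(=O)c1cc(OC)c(OCc2ccccc2)c(OC)c1
F3 | step 7 | benzyl 4-({(2R)-1-[4-(benzyloxy)-3,5-dimethoxyphenyl]-1,3-dihydroxypropan-2-yl}oxy)-3-methoxybenzoate, mixture of C1 epimers | COc1cc(C(=O)OCc2ccccc2)ccc1O[C@H](CO)C(O)c1cc(OC)c(OCc2ccccc2)c(OC)c1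
F4 | step 7 | 4-{[(2R)-1,3-dihydroxy-1-(4-hydroxy-3,5-dimethoxyphenyl)propan-2-yl]oxy}-3-methoxybenzoic acid, mixture of C1 epimers | COc1cc(C(=O)O)ccc1O[C@H](CO)C(O)c1cc(OC)c(O)c(OC)c1
F5 | step 5 | benzyl 4-({(Z)-2-[4-(benzyloxy)-3,5-dimethoxyphenyl]-2-[(tert-butyldimethylsilyl)oxy]ethenyl}oxy)-3-methoxybenzoate | COc1cc(C(=O)OCc2ccccc2)ccc1O/C=C(\O[Si](C)(C)C(C)(C)C)c1cc(OC)c(OCc2ccccc2)c(OC)c1
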